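(The runs were generated by integration on assumed constants, and the scatter is random.)

common to all: solid substrate 0.85 M

| charge | partner | remark | time |
|---|---|---|---|
| spring | 1.4 M | run made earlier |  |
| dawn | 1.8 M | run made earlier |  |
| north-east | 2.12 M |  | 10 min |
| south-west | 1.70 M |  | 10 min |

| run | time / min | triple product / % | bis adduct / % | solid substrate / % |
|---|---|---|---|---|
| spring | 1.00 | 0.3 | 1.0 | 87.6 |
| spring | 2.00 | 2.5 | 4.0 | 80.6 |
| spring | 3.00 | 3.9 | 5.5 | 73.5 |
| spring | 4.00 | 5.2 | 6.3 | 67.5 |
| spring | 5.00 | 8.5 | 7.1 | 60.8 |
| dawn | 0.417 | 0 | 0.1 | 94.4 |
| dawn | 0.833 | 0.3 | 0.8 | 90.6 |
| dawn | 1.33 | 1.0 | 1.7 | 85.6 |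
| dawn | 2.50 | 2.7 | 5.6 | 76.2 |
| dawn | 5.00 | 11.7 | 7.9 | 56.9 |

(scatter of a reading: 0.5 percentage points)

- given per volume of solution although it is solid: solid substrate
- at the start none of the solid substrate is in solution

* which of these holds the largest part of the solid substrate at the end of north-east (bis adduct / solid substrate / single product / triple product)
* which of these holds the largest part of the solid substrate at the end of south-west (bis adduct / solid substrate / single product / triple product)
* triple product at the end of south-west, in percent of the solid substrate charged

1. I started from the amounts: south-west holds twice as much partner as solid substrate, so I wrote the balance of the solid substrate, in which whatever is neither solid, bis adduct nor triple product stands as an unread gap.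

2. On the fastest rung, the gap in the dawn run read 5.50 % after 0.417 min and 23.5 % after 5.00 min, so it filled at 0.132 /min at first and then more slowly, at 0.0393 /min.

3. On the next rung, in the last minute of the spring run, bis adduct rose by 0.8 percentage points, less than triple product, which rose by 3.3 points.

4. Last came the solid substrate, for which I read an emptying time, 14.9 min in the spring run and 12.2 min in the dawn run, as the charge over its fall per minute from first to last reading. South-west's 1.70 M of partner lies between those runs, and both times exceed its 10 min, so I reckoned 18.0 % to 32.9 % of the solid substrate still solid at its end, and named no leader.

5. The forecast named single product for north-east and single product for south-west, with triple product at 25 % (20 % to 30 %) in south-west: “Single product leads in both, though less clearly in north-east.”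

6. North-east ended led by triple product at 33.4 %, and south-west by solid substrate at 30.5 %, with triple product at 24.7 %.

    starting material + partner → single product (k = 0.00976 /M/s)
    partner + single product → bis adduct (k = 0.0159 /M/s)
    partner + bis adduct → triple product (k = 0.00580 /M/s)
    single product → decomposed reagent (k = 0.0122 /s)
    solid substrate ⇌ starting material, rate k5*(cs5 - [starting material]) while solid is left; crystals form when [starting material] > cs5 (solubility = 0.120 M, k = 0.0218 /s)

7. South-west's end solid corresponds to an emptying time of 14.4 min, against my 12.2 min and 14.9 min. At 3.98 min in south-west, single product had a half-life of 0.56 min by the making of bis adduct, far shorter than the run's 10 min, and it was made 1.00 times as fast as used up, each step taken net, which makes it a short-lived intermediate in quasi-steady state, ending at 3.16 %.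

8. For the neighbour of south-west with 0.34 M of solid substrate, the same pace gives an emptying time of 4.89 min to 5.97 min, shorter than 10 min. Computed, that flask ends with 0 % solid substrate and 54.4 % triple product.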